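Dawn, winter and dusk each get half the solid reagent of Friday's run on the same substrate, and that comparison is where we start on your quick number.

the same everywhere: substrate 0.45 M

| charge | solid reagent | temperature | remark | time |
|---|---|---|---|---|
| Friday's | 0.81 M | 35 °C | run made earlier |  |
| dawn | 0.405 M | 35 °C |  | 20 h |
| winter | 0.405 M | −25 °C |  | 20 h |
| dusk | 0.405 M | 5 °C |  | 20 h |

Friday's run (percent of the substrate charged)

| time / h | target / % | substrate / % |
|---|---|---|
| 0.500 | 10.4 | 58.9 |
| 1.50 | 13.5 | 1.1 |
| 3.00 | 7.8 | 0 |
| 4.00 | 6.5 | 0 |
| 6.00 | 3.7 | 0.3 |

(readings scatter by 0.5 percentage points)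

- given per volume of solution although it is solid: solid reagent
- at the start none of the solid reagent is in solution
- the earlier runs do not show what temperature does; that part of a forecast is a guess

* which flask leads in amount of target, in percent of the substrate charged ("all alike" within 1.5 percentage points) (dawn / winter / dusk / all alike)
* how much target is there at the end, in percent of the substrate charged: dawn
* how much target is there at the end, in percent of the substrate charged: winter
* how much target is there at the end, in percent of the substrate charged: dusk

Friday's run, charged with 1.80 of reagent per substrate, read 0% substrate at 3.00 h. So we assume that one reagent consumes one substrate, which that run doesn't prove, and we count the fraction left rather than the fraction made: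

left at the stop = 1 − reagent charge / substrate charge = 10.0%

substrate left − unspent reagent, solid and dissolved together, as a fraction of the substrate charge = the same number, at any moment

This is the stop fraction, the part of the substrate that outlasts its limiting reagent. On that assumption it contains no rate constant, so temperature enters by how soon a flask arrives there. It bounds the substrate, though, and tells us nothing of the target.

For the target we have no better figure than your hunch, the forecast: 4% in dawn, 4% in winter, 11% in dusk, with dusk leading. Its ground for dusk is “with less reagent it should lead”. The temperature part of it is a guess, since the earlier runs don't show what temperature does.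

    intermediate ⇌ target (K = 1.10, k = 0.0180 min⁻¹, Ea = 75.0 kJ mol⁻¹, ΔH = 4.00 kJ mol⁻¹)
    intermediate ⇌ isomer of the product A (K = 240, k = 0.00120 min⁻¹, Ea = 82.0 kJ mol⁻¹, ΔH = −8.00 kJ mol⁻¹)
    target ⇌ isomer of the product B (K = 2.70, k = 0.00160 min⁻¹, Ea = 91.0 kJ mol⁻¹, ΔH = 6.00 kJ mol⁻¹)
    solid reagent ⇌ partner, rate k4*(cs4 - [partner]) while solid is left; crystals form when [partner] > cs4 (solubility = 0.240 M, k = 0.0280 min⁻¹)
    substrate + partner → intermediate + released group (k = 0.0930 L mol⁻¹ min⁻¹, Ea = 72.0 kJ mol⁻¹)
    (constants at 5 °C)

The flasks give 0.709% target in dawn, 7.51% in winter and 14.5% in dusk, so dusk leads as forecast. At 20.0 h, dawn has 10% substrate left and dusk 10%, which is the stop fraction. Winter read at 3.0 d has solid reagent at 0% of its own charge, 25.4% substrate and partner, the dissolved reagent, at 15.4% of the substrate charge. The difference, 10.0%, stands near the stop fraction. Dusk's lead belongs to the asked time: winter read at 3.0 d holds 28.6% target, more than dusk's 14.5% at 20.0 h.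

(Readings and results are calculated with constants of no real substance; scatter was added.)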